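## Retrosynthetic overview

1. The target is traced back to its 7(11)-en-8-one: a singlet-oxygen ene reaction puts oxygen on C11 and moves the alkene to C6=C7. The enone comes from the C8 ketone and acetone (C7–C11). The O3 angelate and O4 acetate are placed on a cis-3α,4α-diol before ring B is elaborated.
2. The diol comes from a C8-ketalised 4-methyl-Δ4-3-ketone: Li/NH3 with silyl trapping (5α-H, trans fusion), Rubottom oxidation (4α-O), L-Selectride (3α-OH).
3. The enone ketal comes from a bicyclic 1,4-diene-3,8-dione by hydrogenation of C1=C2 and ketalisation of C8.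
4. Key disconnection C9–C10: the dienedione comes from 1-diazo-4-(3-hydroxy-2,6-dimethylphenyl)butan-2-one. The strategy rests on ring A (C1–C5, C10) carrying oxygen on C3, methyl C15 on the neighbouring C4 and methyl C14 on C10 para to C3. This is a 2,4-dimethylphenol whose para carbon C10 is alkylated by carbene carbon C9 from the tether on C5.
5. Ring order: ring A is the purchased arene (side chain by Negishi coupling, O3 by bromination/hydroxylation, C9 from TMS-diazomethane); ring B is closed in step 7.

Key step: step 7

Remark: eudesmane numbering is used throughout (β = face of the C10 methyl C14); the ligand in step 7 is to be used as the enantiomer that delivers the drawn configuration at C10.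

## Route

Step 1
Reactants: 1 2-bromo-1,3-dimethylbenzene; 2 (3-ethoxy-3-oxopropyl)zinc bromide (0.5 M in THF)
Product: 3 ethyl 3-(2,6-dimethylphenyl)propanoate
Conditions: Pd(OAc)2 (2 mol %), SPhos (4 mol %), THF, 65 °C
Reagents that add atoms: none
Why: Negishi sp2–sp3 cross-coupling, in which the ester-bearing alkylzinc transmetallates without touching its own ester and the bulky electron-rich biarylphosphine allows oxidative addition and reductive elimination at the di-ortho-substituted bromide.

Step 2
Reactants: 3 ethyl 3-(2,6-dimethylphenyl)propanoate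
Product: 4 ethyl 3-(3-bromo-2,6-dimethylphenyl)propanoate
Conditions: Br2 (1.0 equiv), Fe powder (5 mol %), CH2Cl2, 0 °C, dark
Reagents that add atoms: bromine BrBr
Why: Electrophilic aromatic bromination, directed to the ring carbon that is ortho to one methyl and para to the other, whereas the only other kind of free position, para to the side chain, is meta to both methyls and is activated by one alkyl group instead of two; dark Lewis-acidic conditions avoid benzylic bromination and the first bromine deactivates the ring against a second.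

Step 3
Reactants: 4 ethyl 3-(3-bromo-2,6-dimethylphenyl)propanoate
Product: 5 3-(3-hydroxy-2,6-dimethylphenyl)propanoic acid
Conditions: Pd2(dba)3 (2 mol %), t-BuXPhos (8 mol %), KOH (4 equiv), dioxane/H2O 1:1, 100 °C; then 2 M HCl
Reagents that add atoms: potassium hydroxide [K+].[OH-]
Why: Palladium-catalysed C–O coupling of the aryl bromide with hydroxide (hydroxylation), with saponification of the ethyl ester by the same base, so that one operation should deliver the phenol acid.

Step 4
Reactants: 5 3-(3-hydroxy-2,6-dimethylphenyl)propanoic acid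
Product: 6 3-(3-acetoxy-2,6-dimethylphenyl)propanoic acid
Conditions: Ac2O (1.2 equiv), 2 M aq NaOH, 0 °C; then HCl to pH 2
Reagents that add atoms: acetic anhydride CC(=O)OC(C)=O
Why: Schotten–Baumann acetylation in aqueous alkali, where the phenoxide is acylated faster than the anhydride hydrolyses and any mixed anhydride at the carboxylate is hydrolysed back, so only the phenol is masked against the acid chloride of step 5.

Step 5
Reactants: 6 3-(3-acetoxy-2,6-dimethylphenyl)propanoic acid; 7 (trimethylsilyl)diazomethane
Product: 9 4-(3-acetoxy-2,6-dimethylphenyl)-1-diazobutan-2-one, via acid chloride 8 (not isolated)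
Conditions: (COCl)2, DMF (cat.), CH2Cl2, 0 °C to rt, evaporate; then 7 (1.5 equiv), Et3N (1.1 equiv), THF/MeCN 1:1, 0 °C; aq NaHCO3
Reagents that add atoms: oxalyl chloride ClC(=O)C(Cl)=O (chlorine of 8)
Why: Acid chloride formation and C-acylation of the silyl diazomethane (first stage of an Arndt–Eistert sequence), the silyl group being lost on aqueous work-up and triethylamine taking up HCl before it can add to the diazoketone; the aryl acetate is inert.

Step 6
Reactants: 9 4-(3-acetoxy-2,6-dimethylphenyl)-1-diazobutan-2-one
Product: 10 1-diazo-4-(3-hydroxy-2,6-dimethylphenyl)butan-2-one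
Conditions: K2CO3 (0.5 equiv), MeOH, 0 °C; pH 7 buffer
Reagents that add atoms: none
Why: Base-catalysed transesterification (methanolysis) of the aryl acetate, whose phenoxide is a good leaving group, under conditions to which an α-diazoketone is stable.

Step 7
Reactants: 10 1-diazo-4-(3-hydroxy-2,6-dimethylphenyl)butan-2-one
Product: 11 (4aS)-1,4a-dimethyl-4a,5,7,8-tetrahydronaphthalene-2,6-dione (eudesmane numbering: 1,4-diene-3,8-dione, 10β-methyl)
Conditions: [Cu(MeCN)4]PF6 (5 mol %), t-Bu-BOX (6 mol %, the enantiomer selected for the (4aS) product), CH2Cl2, 40 °C, 10 added over 8 h (final 0.01 M)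
Reagents that add atoms: none
Why: Proposed new method: the chiral copper(I) bis(oxazoline) complex extrudes N2 from 10 to give an electrophilic copper carbene at C9, which is attacked by arene carbon C10 para to the free hydroxyl on C3; the cyclohexadienyl cation cannot rearomatise because C10 carries methyl C14, so it loses the phenolic proton and the C9–copper bond is protonated, leaving the cross-conjugated 1,4-dien-3-one and the C8 ketone. The closest known reaction types are the racemic copper- or acid-promoted intramolecular para-alkylation of phenols by diazoketones to 4,4-disubstituted cyclohexadienones and the copper–bis(oxazoline)-catalysed enantioselective intramolecular Buchner reaction of 1-diazo-4-arylbutan-2-ones, in which the same kind of carbene attacks the ipso–ortho bond of the arene. Ring B (C5–C10) closes as a six-membered carbocycle by bonding C9 to the ring carbon ortho to the tether, formally 6-endo with respect to the C5–C10 aromatic bond; attack at the ipso carbon C5 (five-membered ring) is not assisted because C5 is meta to the hydroxyl. C10 is the only new stereocentre and the substrate is achiral, so its configuration is decided solely by which enantiotopic face of the arene at C10 meets the carbene inside the C2-symmetric ligand pocket. The step needs para (C10) over ortho (C4) attack and C-alkylation over O–H insertion or Buchner ring expansion: C4 is flanked by the hydroxyl and the tether and would give the less stable linearly conjugated dienone, the oxygen on C3 should open any C5–C9–C10 norcaradiene toward the dienone by cleaving C5–C9, and slow addition at high dilution suppresses intermolecular O–H insertion.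

Step 8
Reactants: 11 (4aS)-1,4a-dimethyl-4a,5,7,8-tetrahydronaphthalene-2,6-dione
Product: 12 (4aR)-1,4a-dimethyl-4,4a,7,8-tetrahydronaphthalene-2,6(3H,5H)-dione (4-ene-3,8-dione, 10β-methyl)
Conditions: H2 (1 atm), RhCl(PPh3)3 (5 mol %), benzene/EtOH 1:1, rt
Reagents that add atoms: none
Why: Homogeneous hydrogenation with Wilkinson's catalyst, which reduces the disubstituted C1=C2 bond of cross-conjugated 1,4-dien-3-ones and leaves the tetrasubstituted C4=C5 bond and both carbonyls untouched, as in the steroid 1,4-dien-3-one series; C10 is not affected (the descriptor changes only through CIP priorities).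

Step 9
Reactants: 12 (4aR)-1,4a-dimethyl-4,4a,7,8-tetrahydronaphthalene-2,6(3H,5H)-dione
Product: 13 (10R)-8,8-ethylenedioxy-11,12,13-trinoreudesm-4-en-3-one
Conditions: HOCH2CH2OH (3 equiv), PPTS (10 mol %), benzene, reflux, Dean–Stark
Reagents that add atoms: ethylene glycol OCCO
Why: Acid-catalysed ketalisation, selective because the saturated C8 carbonyl is far more electrophilic than the conjugated tetrasubstituted C3 enone carbonyl; it protects C8 against the dissolving-metal and hydride steps.

Step 10
Reactants: 13 (10R)-8,8-ethylenedioxy-11,12,13-trinoreudesm-4-en-3-one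
Product: 15 3-trimethylsilyloxy-8,8-ethylenedioxy-11,12,13-trinor-5α-eudesm-3-ene, via lithium enolate 14 (not isolated)
Conditions: Li (2.5 equiv), NH3/THF, t-BuOH (1.0 equiv), −78 °C; isoprene; evaporate NH3; TMSCl (3 equiv), Et3N, THF, −78 to 0 °C
Reagents that add atoms: lithium [Li] (lithium of 14); chlorotrimethylsilane C[Si](C)(C)Cl
Why: Dissolving-metal (Birch-type) enone reduction with regiospecific enolate trapping (reductive silylation), in which C5 is protonated axially, anti to the angular methyl, setting 5α-H and the trans ring fusion, and the C3 enolate, formed only as the Δ3 isomer, is silylated on oxygen.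

Step 11
Reactants: 15 3-trimethylsilyloxy-8,8-ethylenedioxy-11,12,13-trinor-5α-eudesm-3-ene
Product: 18 4α-hydroxy-8,8-ethylenedioxy-11,12,13-trinor-5α-eudesman-3-one (4β-methyl), via silyloxy epoxide 16 (not isolated), via 4-silyloxy ketone 17 (not isolated)
Conditions: mCPBA (1.1 equiv), NaHCO3, CH2Cl2, −20 to 0 °C; then K2CO3, MeOH, 0 °C
Reagents that add atoms: 3-chloroperoxybenzoic acid OOC(=O)c1cccc(Cl)c1
Why: Rubottom oxidation, in which the peracid epoxidises the enol ether from the α face, opposite the axial C10 methyl that shields the β face of C4, the silyloxy epoxide opens with 1,4-silyl shift and methanolysis frees the tertiary alcohol, so C4 should carry 4α-OH and 4β-methyl.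

Step 12
Reactants: 18 4α-hydroxy-8,8-ethylenedioxy-11,12,13-trinor-5α-eudesman-3-one
Product: 19 8,8-ethylenedioxy-11,12,13-trinor-5α-eudesmane-3α,4α-diol
Conditions: L-Selectride (2.5 equiv), THF, −78 °C; then H2O
Reagents that add atoms: none
Why: Ketone reduction by a bulky trialkylborohydride, which approaches C3 along the equatorial trajectory (β face) to avoid the axial hydrogens on C1 and C5 and so should give the axial 3α-alcohol cis to the 4α-hydroxyl, as known for 4,4-disubstituted 3-oxo decalins and steroids.

Step 13
Reactants: 19 8,8-ethylenedioxy-11,12,13-trinor-5α-eudesmane-3α,4α-diol; 20 angelic acid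
Product: 22 3α-angeloyloxy-8,8-ethylenedioxy-11,12,13-trinor-5α-eudesman-4α-ol, via angeloyl 2,4,6-trichlorobenzoyl anhydride 21 (not isolated)
Conditions: 20, 2,4,6-trichlorobenzoyl chloride, Et3N, toluene, rt, 2 h; then 19, toluene, 80 °C (no DMAP)
Reagents that add atoms: 2,4,6-trichlorobenzoyl chloride ClC(=O)c1c(Cl)cc(Cl)cc1Cl (aroyl group of 21)
Why: Mixed-anhydride (Yamaguchi-type) esterification without nucleophilic catalyst, in which the alcohol attacks the unhindered angeloyl carbonyl, the absence of DMAP avoids Z-to-E isomerisation to the tiglate, and the secondary 3α-hydroxyl reacts while the tertiary 4α-hydroxyl does not.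

Step 14
Reactants: 22 3α-angeloyloxy-8,8-ethylenedioxy-11,12,13-trinor-5α-eudesman-4α-ol
Product: 23 4α-acetoxy-3α-angeloyloxy-8,8-ethylenedioxy-11,12,13-trinor-5α-eudesmane
Conditions: Ac2O (10 equiv), DMAP (2 equiv), Et3N, ClCH2CH2Cl, 50 °C
Reagents that add atoms: acetic anhydride CC(=O)OC(C)=O
Why: DMAP-catalysed acylation of a tertiary alcohol under forcing conditions via the acetylpyridinium ion, the equatorial 4α-hydroxyl being the only free hydroxyl and the ketal and angelate being stable to the weakly basic medium.

Step 15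
Reactants: 23 4α-acetoxy-3α-angeloyloxy-8,8-ethylenedioxy-11,12,13-trinor-5α-eudesmane
Product: 24 4α-acetoxy-3α-angeloyloxy-11,12,13-trinor-5α-eudesman-8-one
Conditions: 1 M HCl, THF, 25 °C
Reagents that add atoms: water O
Why: Acid-catalysed hydrolysis of the dioxolane under dilute room-temperature conditions that should not cleave the angelate or the tertiary acetate.

Step 16
Reactants: 24 4α-acetoxy-3α-angeloyloxy-11,12,13-trinor-5α-eudesman-8-one; 25 acetone
Product: 28 4α-acetoxy-3α-angeloyloxy-11-hydroxy-5α-eudesman-8-one (7β side chain), via lithium enolate 26 (not isolated), via chlorozinc enolate 27 (not isolated)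
Conditions: LDA (1.05 equiv), THF, −78 °C; ZnCl2 (1.1 equiv); 25 (3 equiv), −78 to −40 °C; aq NH4Cl
Reagents that add atoms: lithium diisopropylamide CC(C)N([Li])C(C)C (lithium of 26); zinc chloride Cl[Zn]Cl (ZnCl of 27)
Why: Directed aldol addition, in which LDA removes the axial proton at C7 (the less hindered α position, C9 being neopentyl) faster than it attacks the esters and the zinc enolate adds to acetone to give a chelated aldolate that resists retro-aldol cleavage; the new C7 centre is expected mainly equatorial (7β) and is removed in step 17.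

Step 17
Reactants: 28 4α-acetoxy-3α-angeloyloxy-11-hydroxy-5α-eudesman-8-one
Product: 30 4α-acetoxy-3α-angeloyloxy-5α-eudesm-7(11)-en-8-one, via tertiary mesylate 29 (not isolated)
Conditions: MsCl (3 equiv), Et3N (6 equiv), DMAP (cat.), CH2Cl2, 0 to 40 °C
Reagents that add atoms: methanesulfonyl chloride CS(Cl)(=O)=O (mesyl group of 29)
Why: Dehydration by mesylation (sulfene mechanism, which reaches tertiary alcohols) and E1cB elimination through the C7 enolate, which should give the conjugated tetrasubstituted 7(11)-alkene directly.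

Step 18
Reactants: 30 4α-acetoxy-3α-angeloyloxy-5α-eudesm-7(11)-en-8-one
Product: 32 4α-acetoxy-3α-angeloyloxy-11-hydroxy-5α-eudesm-6-en-8-one (target), via 11-hydroperoxide 31 (not isolated)
Conditions: O2, tetraphenylporphyrin (cat.), CH2Cl2, visible light, 0 °C; then PPh3 (1.2 equiv), 0 °C to rt
Reagents that add atoms: oxygen O=O
Why: Schenck ene reaction of singlet oxygen with an s-cis-locked α,β-unsaturated ketone, in which by the geminal effect hydrogen is taken from C6 (the alkyl group on C7 geminal to the carbonyl), oxygen adds to C11 and the alkene moves to C6=C7, the phosphine then reducing the tertiary hydroperoxide; the tetrasubstituted enone should react faster than the trisubstituted electron-poor angelate, and no stereocentre is touched.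

## Compound list

1 | 2-bromo-1,3-dimethylbenzene | Cc1cccc(C)c1Br | starting material
2 | (3-ethoxy-3-oxopropyl)zinc bromide | CCOC(=O)CC[Zn]Br | starting material
3 | ethyl 3-(2,6-dimethylphenyl)propanoate | CCOC(=O)CCc1c(C)cccc1C | intermediate
4 | ethyl 3-(3-bromo-2,6-dimethylphenyl)propanoate | CCOC(=O)CCc1c(C)ccc(Br)c1C | intermediate
5 | 3-(3-hydroxy-2,6-dimethylphenyl)propanoic acid | OC(=O)CCc1c(C)ccc(O)c1C | intermediate
6 | 3-(3-acetoxy-2,6-dimethylphenyl)propanoic acid | CC(=O)Oc1ccc(C)c(CCC(=O)O)c1C | intermediate
7 | (trimethylsilyl)diazomethane | C[Si](C)(C)C=[N+]=[N-] | starting material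
8 | 3-(3-acetoxy-2,6-dimethylphenyl)propanoyl chloride | CC(=O)Oc1ccc(C)c(CCC(=O)Cl)c1C | intermediate
9 | 4-(3-acetoxy-2,6-dimethylphenyl)-1-diazobutan-2-one | CC(=O)Oc1ccc(C)c(CCC(=O)C=[N+]=[N-])c1C | intermediate
10 | 1-diazo-4-(3-hydroxy-2,6-dimethylphenyl)butan-2-one | Cc1c(O)ccc(C)c1CCC(=O)C=[N+]=[N-] | intermediate
11 | (4aS)-1,4a-dimethyl-4a,5,7,8-tetrahydronaphthalene-2,6-dione | O=C1C=C[C@]2(C)CC(=O)CCC2=C1C | intermediate
12 | (4aR)-1,4a-dimethyl-4,4a,7,8-tetrahydronaphthalene-2,6(3H,5H)-dione | O=C1CC[C@]2(C)CC(=O)CCC2=C1C | intermediate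
13 | (10R)-8,8-ethylenedioxy-11,12,13-trinoreudesm-4-en-3-one | O=C1CC[C@]2(C)CC3(OCCO3)CCC2=C1C | intermediate
14 | lithium Δ3-enolate of the trans-fused 3-ketone (5α-H) | [Li]OC=1CC[C@]2(C)CC3(OCCO3)CC[C@H]2C=1C | intermediate
15 | 3-trimethylsilyloxy-8,8-ethylenedioxy-11,12,13-trinor-5α-eudesm-3-ene | C[Si](C)(C)OC=1CC[C@]2(C)CC3(OCCO3)CC[C@H]2C=1C | intermediate
16 | 3α,4α-epoxy-3β-trimethylsilyloxy-8,8-ethylenedioxy-11,12,13-trinor-5α-eudesmane | C[Si](C)(C)O[C@@]15CC[C@]2(C)CC3(OCCO3)CC[C@H]2[C@]1(C)O5 | intermediate
17 | 4α-trimethylsilyloxy-8,8-ethylenedioxy-11,12,13-trinor-5α-eudesman-3-one | O=C1CC[C@]2(C)CC3(OCCO3)CC[C@H]2[C@]1(C)O[Si](C)(C)C | intermediate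
18 | 4α-hydroxy-8,8-ethylenedioxy-11,12,13-trinor-5α-eudesman-3-one | O=C1CC[C@]2(C)CC3(OCCO3)CC[C@H]2[C@]1(C)O | intermediate
19 | 8,8-ethylenedioxy-11,12,13-trinor-5α-eudesmane-3α,4α-diol | O[C@@H]1CC[C@]2(C)CC3(OCCO3)CC[C@H]2[C@]1(C)O | intermediate
20 | angelic acid, (Z)-2-methylbut-2-enoic acid | C/C=C(/C)C(=O)O | starting material
21 | angeloyl 2,4,6-trichlorobenzoyl anhydride | C/C=C(/C)C(=O)OC(=O)c1c(Cl)cc(Cl)cc1Cl | intermediate
22 | 3α-angeloyloxy-8,8-ethylenedioxy-11,12,13-trinor-5α-eudesman-4α-ol | C/C=C(/C)C(=O)O[C@@H]1CC[C@]2(C)CC3(OCCO3)CC[C@H]2[C@]1(C)O | intermediate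
23 | 4α-acetoxy-3α-angeloyloxy-8,8-ethylenedioxy-11,12,13-trinor-5α-eudesmane | C/C=C(/C)C(=O)O[C@@H]1CC[C@]2(C)CC3(OCCO3)CC[C@H]2[C@]1(C)OC(C)=O | intermediate
24 | 4α-acetoxy-3α-angeloyloxy-11,12,13-trinor-5α-eudesman-8-one | C/C=C(/C)C(=O)O[C@@H]1CC[C@]2(C)CC(=O)CC[C@H]2[C@]1(C)OC(C)=O | intermediate
25 | acetone | CC(C)=O | starting material
26 | lithium Δ7-enolate of 24 | C/C=C(/C)C(=O)O[C@@H]1CC[C@]2(C)CC(O[Li])=CC[C@H]2[C@]1(C)OC(C)=O | intermediate
27 | chlorozinc Δ7-enolate of 24 | C/C=C(/C)C(=O)O[C@@H]1CC[C@]2(C)CC(O[Zn]Cl)=CC[C@H]2[C@]1(C)OC(C)=O | intermediate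
28 | 4α-acetoxy-3α-angeloyloxy-11-hydroxy-5α-eudesman-8-one (7β side chain) | C/C=C(/C)C(=O)O[C@@H]1CC[C@]2(C)CC(=O)[C@@H](C(C)(C)O)C[C@H]2[C@]1(C)OC(C)=O | intermediate
29 | 11-O-mesylate of 28 | C/C=C(/C)C(=O)O[C@@H]1CC[C@]2(C)CC(=O)[C@@H](C(C)(C)OS(C)(=O)=O)C[C@H]2[C@]1(C)OC(C)=O | intermediate
30 | 4α-acetoxy-3α-angeloyloxy-5α-eudesm-7(11)-en-8-one | C/C=C(/C)C(=O)O[C@@H]1CC[C@]2(C)CC(=O)C(=C(C)C)C[C@H]2[C@]1(C)OC(C)=O | intermediate
31 | 4α-acetoxy-3α-angeloyloxy-11-hydroperoxy-5α-eudesm-6-en-8-one | C/C=C(/C)C(=O)O[C@@H]1CC[C@]2(C)CC(=O)C(C(C)(C)OO)=C[C@H]2[C@]1(C)OC(C)=O | intermediate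
32 | (3R,4S,5R,10R)-4-acetoxy-3-angeloyloxy-11-hydroxyeudesm-6-en-8-one (3α-OAng, 4α-OAc, 5α-H, 10β-Me) | C/C=C(/C)C(=O)O[C@@H]1CC[C@]2(C)CC(=O)C(C(C)(C)O)=C[C@H]2[C@]1(C)OC(C)=O | target

## Step count and risks

Total step count: 18. Longest linear sequence: 18 steps (1 to 32; compounds 2, 7, 20 and 25 are purchased partners).

Steps most likely to fail:

Step 7. The carbene may be diverted to O–H insertion between two molecules, to cyclopropanation and ring expansion of the arene, or to ortho attack at C4, or the two faces of C10 may be poorly discriminated. The fallback abandons the carbene chemistry and reaches 13 by a known asymmetric Robinson annulation. It does not set out from a numbered compound: it replaces steps 1–9, starts from commercial racemic 7-methyl-1,4-dioxaspiro[4.5]decan-8-one F1 and comes back to the route at 13. Ketone F1 is condensed with (R)-1-phenylethylamine to the imine F2 in refluxing toluene with removal of water. The secondary enamine tautomer of F2 then adds to pent-1-en-3-one in THF at rt, a deracemising Michael addition on the face left open by the auxiliary, and gives the Michael adduct imine F3 with the quaternary C10 in place. Aqueous acetic acid hydrolyses F3 to the diketone (R)-7-methyl-7-(3-oxopentyl)-1,4-dioxaspiro[4.5]decan-8-one F4 and sets the amine free, and NaOMe in MeOH closes ring A of F4 by aldol condensation to 13. By analogy with the sense known for 2-methylcyclohexanone, the (R)-amine is expected to give the 10β-methyl series.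

Step 13. Acylation of the hindered axial 3α-hydroxyl may be slow, and the activated acid may isomerise from Z to E (tiglate formation); forcing the later tertiary acetylation could add to this. The fallback builds the angelate double bond on the molecule; it sets out from 19 and comes back at 23. Diol 19 is esterified at O3 with 2-[bis(2,2,2-trifluoroethoxy)phosphoryl]propanoic acid, DCC and DMAP in CH2Cl2, to the 3-O-phosphonopropanoate F5 of the diol, and the tertiary hydroxyl of F5 is acetylated with Ac2O, DMAP and Et3N to the 4-acetate F6 of that ester. A Still–Gennari olefination of F6 with KHMDS, 18-crown-6 and acetaldehyde in THF at −78 °C then forms the (Z)-2-methylbut-2-enoate and gives 23.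

Step 16. Enolisation may occur toward C9 or at the esters, the acetate on O4 may transfer to the C7 enolate, or the aldol addition may reverse. The fallback avoids a free metal enolate; it sets out from 24 and comes back at 28. Soft enolisation of 24 with TMSOTf and Et3N in CH2Cl2 at 0 °C gives the Δ7 trimethylsilyl enol ether F7 of the ketone, and a Mukaiyama aldol addition of F7 to acetone with TiCl4 in CH2Cl2 at −78 °C gives 28.

## Further compounds

F1 | step 7 | 7-methyl-1,4-dioxaspiro[4.5]decan-8-one (racemic, commercial) | CC1CC2(CCC1=O)OCCO2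
F2 | step 7 | imine of F1 with (R)-1-phenylethylamine | C[C@@H](N=C1CCC2(CC1C)OCCO2)c1ccccc1
F3 | step 7 | Michael adduct imine with quaternary C10 | CCC(=O)CC[C@]1(C)CC2(OCCO2)CCC1=N[C@H](C)c1ccccc1
F4 | step 7 | (R)-7-methyl-7-(3-oxopentyl)-1,4-dioxaspiro[4.5]decan-8-one | CCC(=O)CC[C@]1(C)CC2(OCCO2)CCC1=O
F5 | step 13 | 3-O-[2-(bis(2,2,2-trifluoroethoxy)phosphoryl)propanoyl] derivative of 19 | CC(C(=O)O[C@@H]1CC[C@]2(C)CC3(OCCO3)CC[C@H]2[C@]1(C)O)P(=O)(OCC(F)(F)F)OCC(F)(F)F
F6 | step 13 | 4-O-acetate of F5 | CC(C(=O)O[C@@H]1CC[C@]2(C)CC3(OCCO3)CC[C@H]2[C@]1(C)OC(C)=O)P(=O)(OCC(F)(F)F)OCC(F)(F)F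
F7 | step 16 | Δ7 trimethylsilyl enol ether of 24 | C/C=C(/C)C(=O)O[C@@H]1CC[C@]2(C)CC(O[Si](C)(C)C)=CC[C@H]2[C@]1(C)OC(C)=O
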